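Read the other capture product of the ash run before you look at the target.

| flask | substrate | first nucleophile | second nucleophile | temperature | remark | time |
|---|---|---|---|---|---|---|
| ash | 0.050 M | 0.055 M | 0.035 M | 85 °C | run made earlier |  |
| maple | 0.050 M | 0.028 M | 0.035 M | 96 °C | run made earlier |  |
| cedar | 0.050 M | 0.11 M | 0.035 M | 85 °C | run made earlier |  |
| green | 0.050 M (fed, over 80 min) | 0.0550 M | 0.0350 M | 90 °C | all else is in the flask from the start; the feed brings no volume worth counting | 6.0 h |
| red | 0.050 M | 0.0550 M | 0.0350 M |  | everything together at the start at 70 °C, warmed to 90 °C at 80 min | 6.0 h |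
| violet | 0.050 M | 0.0550 M | 0.0350 M | 90 °C | everything together at the start | 6.0 h |
| ochre | 0.050 M | 0.0550 M (fed, over 80 min) | 0.0350 M |  | the addition at 70 °C, then warmed to 90 °C; the feed brings no volume worth counting | 6.0 h |

| run | time / h | target / % | other capture product / % |
|---|---|---|---|
| ash | 0.250 | 5.8 | 2.9 |
| ash | 0.667 | 12.3 | 6.3 |
| ash | 1.50 | 21.3 | 5.4 |
| ash | 4.00 | 36.6 | 7.1 |
| maple | 0.833 | 8.0 | 2.8 |
| maple | 2.00 | 12.8 | 1.6 |
| maple | 2.50 | 16.0 | 2.4 |
| maple | 4.00 | 19.5 | 2.1 |
| cedar | 0.833 | 25.6 | 3.9 |
| cedar | 2.00 | 42.0 | 6.2 |
| cedar | 2.50 | 46.9 | 4.4 |
| cedar | 4.00 | 52.7 | 5.2 |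

(scatter of a reading: 1 percentage point)

- the flask with the highest share of target in target plus other capture product ("all alike" if they lie within 1.5 percentage points) (green / red / violet / ochre / all alike)
- share of target in target plus other capture product at the end, green
- share of target in target plus other capture product at the end, red
- share of target in target plus other capture product at the end, violet
- share of target in target plus other capture product at the end, ochre



1. In ash I saw that product level off near 6.27% of the substrate, or 0.00313 M, against 0.035 M of second nucleophile charged. So I took it that second nucleophile was lost by another route, on a clock of its own.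

2. I assumed a first-order loss. From 2.9% at 0.250 h I read the life of the second nucleophile, the time in which it falls by a factor e: 24.1 min. This rests on one reading with scatter 1 percentage point.

3. I took it that in ash, with everything together, capture ran for about one life against the full substrate. For green I took it that the substrate, under its steady feed, had only begun to build during that life, so I scaled the other capture product by the overlap, life over feed time.

4. Low end of my bracket for green, an estimate: I kept the life and plateau of ash, at 85 °C. The overlap was 0.302, the other capture product 1.89%, and the target ash's 36.6%, so the share was 95.1%.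

5. High end of my bracket, also an estimate, going round again: maple's plateau as read, scaled to the first nucleophile of green, was 1.13%. Its geometric mean with ash gave 2.66% for 90 °C. Putting that fall back into the life gave 10.3 min, an overlap of 0.128 and 0.342% of other capture product. With target equal to the whole charge, the share was 99.7%.

6. I committed to the geometric middle of the two amounts with ash's target: 97.9%.

7. The forecast gave green 92%, violet 89%, red 86% and ochre 79%, with green first: “So I expect green (substrate starved, hot) to be best”.

8. The flasks gave green 98.3%, violet 91.4%, red 81.2% and ochre 77.2%, so green stood highest, and green lay inside my bracket.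

    substrate ⇌ dormant form (K = 1.90, k = 0.0130 min⁻¹, Ea = 118 kJ mol⁻¹, ΔH = −2.00 kJ mol⁻¹)
    second nucleophile + intermediate → other capture product (k = 110 M⁻¹ min⁻¹, Ea = 55.0 kJ mol⁻¹)
    first nucleophile + intermediate → target (k = 94.0 M⁻¹ min⁻¹, Ea = 53.0 kJ mol⁻¹)
    substrate ⇌ intermediate (K = 0.00110, k = 0.0700 min⁻¹, Ea = 99.0 kJ mol⁻¹, ΔH = −34.0 kJ mol⁻¹)
    second nucleophile → decomposed reagent (k = 0.0710 min⁻¹, Ea = 115 kJ mol⁻¹)
    intermediate → side product (k = 0.00960 min⁻¹, Ea = 119 kJ mol⁻¹)
    (constants at 90 °C)

9. In green at 90 °C the second nucleophile had, by its decomposition step alone, a life of 14.1 min against a feed of 80 min, an overlap of 0.176. Green ended with 0.741% of other capture product and violet with 4.03%, a ratio of 0.184.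

10. Now take ochre read at 2.5 h, warmed after its feed of 80 min. By my estimate, a life of 24.1 min leaves about 5.48% of the second nucleophile that stood at warming, so I expected its other capture product to stand close to its final value. The computed flask held 0.257% of the second nucleophile charge and 11.3% of other capture product, the same 11.3% as at 6.00 h, with a share of 66.9%.

The earlier runs and the new flask were computed with constants of no real substance; noise was put on by code.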